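**Retrosynthetic overview**

- The strategy rests on C2 of the dihydropyran ring: a fully substituted ether carbon bonded to O1, C3, the 2-methyl group and C1'. C2, C3 and the 2-methyl map onto the β-carbon, the γ-methyl and the α-carbon of an (E)-3-methyl-2-enal; C4 is the formyl carbon of a salicylaldehyde; the enal formyl carbon is scaffolding.
- Key disconnection: O1–C2 and C3–C4 (plus a temporary C4–O–CH(OH) bridge) are made in one aminocatalytic aldol/oxa-Michael domino of enal 11 and salicylaldehyde 14, giving bridged lactol 16. The benzene ring is bought; the dihydropyran ring closes first and the lactol ring second, both in step 9.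
- Enal 11: Horner–Wadsworth–Emmons homologation of C18 methyl ketone 8, which comes from Grignard reagent 6 and methyl vinyl ketone. Chloride 5 joins (R)-citronellyl bromide (C8') and (S)-1-bromo-3-chloro-2-methylpropane (C4').
- Salicylaldehyde 14: monosilylation and ortho-formylation of methylhydroquinone.
- Endgame: lactol to lactone, hydride cleavage of the benzylic C4–O bond, Barton decarboxylation (the former formyl carbon leaves as CO2), desilylation.

Key step: step 9

Remark: the C6 oxygen is carried as a triisopropylsilyl ether, chosen for selective introduction on methylhydroquinone and for stability towards the magnesium phenoxide formylation and BF3·OEt2. Chroman numbering (O1, C2–C4, C4a–C8a, side chain C1'–C13') is used for the late intermediates.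

**Route**

Step 1
Reactants: 1 (S)-3-bromo-2-methylpropan-1-ol
Product: 2 (S)-1-bromo-3-chloro-2-methylpropane
Conditions: PPh3, N-chlorosuccinimide, THF, 0 °C to rt
Reagents that add atoms: N-chlorosuccinimide, O=C1CCC(=O)N1Cl
Why: Appel-type chlorination in which chloride displaces the alkoxyphosphonium group at the primary carbon, while the much poorer C–Br electrophile and the stereocentre, which is not a reacting carbon, are left alone.

Step 2
Reactants: 3 (R)-citronellyl bromide; 2 (S)-1-bromo-3-chloro-2-methylpropane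
Product: 5 (6S,10R)-11-chloro-2,6,10-trimethylundec-2-ene, via citronellylmagnesium bromide 4 (not isolated)
Conditions: Mg, THF, 40 °C; then 2, Li2CuCl4 (3 mol%), THF, −10 °C to rt
Reagents that add atoms: none
Why: Kochi–Schlosser copper-catalysed sp3–sp3 Grignard cross-coupling, which takes place at the C–Br bond and leaves the C–Cl bond intact, so both stereocentres come unchanged from the two chiral building blocks.

Step 3
Reactants: 5 (6S,10R)-11-chloro-2,6,10-trimethylundec-2-ene
Product: 8 (6R,10S)-6,10,14-trimethylpentadec-13-en-2-one, via Grignard reagent 6 (not isolated), via silyl enol ether 7 (not isolated)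
Conditions: Mg, THF, reflux; then CuBr·SMe2 (10 mol%), Me3SiCl, methyl vinyl ketone, THF, −78 °C; aq. HCl
Reagents that add atoms: methyl vinyl ketone, C=CC(C)=O
Why: Copper-catalysed, chlorosilane-accelerated 1,4-addition of a primary alkyl Grignard reagent to an enone, trapped as the silyl enol ether and hydrolysed on work-up, which adds C2', C1' and the acetyl group without touching the remote alkene or the stereocentres.

Step 4
Reactants: 8 (6R,10S)-6,10,14-trimethylpentadec-13-en-2-one
Product: 9 ethyl (2E,7R,11S)-3,7,11,15-tetramethylhexadeca-2,14-dienoate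
Conditions: (EtO)2P(O)CH2CO2Et, NaH, THF, 0 °C to reflux; chromatography to remove the Z isomer
Reagents that add atoms: triethyl phosphonoacetate, CCOC(=O)CP(=O)(OCC)OCC
Why: Horner–Wadsworth–Emmons olefination of a methyl ketone, expected to favour the E trisubstituted enoate, with the minor Z isomer removed on silica (any residue should converge in step 9, where the dienamine erases this geometry).

Step 5
Reactants: 9 ethyl (2E,7R,11S)-3,7,11,15-tetramethylhexadeca-2,14-dienoate
Product: 10 (2E,7R,11S)-3,7,11,15-tetramethylhexadeca-2,14-dien-1-ol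
Conditions: iBu2AlH, CH2Cl2, −78 °C; aq. potassium sodium tartrate
Reagents that add atoms: none
Why: 1,2-Reduction of an α,β-unsaturated ester to the allylic alcohol by an aluminium hydride, which leaves both C=C bonds and the E geometry untouched.

Step 6
Reactants: 10 (2E,7R,11S)-3,7,11,15-tetramethylhexadeca-2,14-dien-1-ol
Product: 11 (2E,7R,11S)-3,7,11,15-tetramethylhexadeca-2,14-dienal
Conditions: MnO2, CH2Cl2, rt
Reagents that add atoms: none
Why: Chemoselective allylic oxidation with activated MnO2, which stops at the enal and should not isomerise the double bond.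

Step 7
Reactants: 12 methylhydroquinone
Product: 13 2-methyl-4-(triisopropylsilyloxy)phenol
Conditions: iPr3SiCl (1.0 equiv), imidazole, DMF, 0 °C
Reagents that add atoms: chlorotriisopropylsilane, CC(C)[Si](Cl)(C(C)C)C(C)C
Why: Silylation of a phenol with a bulky chlorosilane, expected to prefer the hydroxyl flanked by two hydrogens over the one next to the methyl group, with the regioisomer and the bis-silyl ether separated by chromatography.

Step 8
Reactants: 13 2-methyl-4-(triisopropylsilyloxy)phenol
Product: 14 2-hydroxy-3-methyl-5-(triisopropylsilyloxy)benzaldehyde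
Conditions: MgCl2, Et3N, (CH2O)n, MeCN, reflux
Reagents that add atoms: paraformaldehyde (formaldehyde), C=O
Why: Casnati–Skattebøl magnesium-mediated ortho-formylation, in which the magnesium phenoxide delivers formaldehyde to the only free ortho position and a second formaldehyde oxidises the benzylic alkoxide to the aldehyde.

Step 9
Reactants: 11 (2E,7R,11S)-3,7,11,15-tetramethylhexadeca-2,14-dienal; 14 2-hydroxy-3-methyl-5-(triisopropylsilyloxy)benzaldehyde
Product: 16 (2R,6R)-10-methyl-2-[(4R,8S)-4,8,12-trimethyltridec-11-en-1-yl]-8-(triisopropylsilyloxy)-3,4-dihydro-2H,6H-2,6-methano-1,5-benzodioxocin-4-ol (bridged lactol; 2R,4R in chroman numbering; anomer mixture at the lactol carbon), via hydroxy aldehyde 15 (not isolated)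
Conditions: (R)-2-[bis(3,5-bis(trifluoromethyl)phenyl)(triethylsilyloxy)methyl]pyrrolidine (30 mol%), PhCO2H (30 mol%), toluene, rt
Reagents that add atoms: none
Why: Iminium formation between 11 and the amine, then loss of a proton from the 3-methyl group, gives the cross-conjugated dienamine (which also erases the C2=C3 geometry of 11), and its terminal CH2 adds to the formyl group of 14 in a vinylogous aldol step (C3–C4). The regenerated β,β-disubstituted iminium ion is attacked at its β-carbon by the phenol in a 6-exo-trig oxa-Michael closure of the dihydropyran ring (O1–C2), and after hydrolysis the C4 hydroxyl of 15 adds to the released aldehyde in a 6-exo-trig hemiacetalisation that closes the lactol bridge; this is the known diarylprolinol silyl ether-catalysed aldol/oxa-Michael domino of salicylaldehydes with 3-methyl-2-enals. C2 is set by the catalyst: by analogy with that reaction, the (R)-pyrrolidine should give the 2R centre. C4 is set relative to C2 by the bridge, because only the isomer with the C4 oxygen and the C2 acetaldehyde arm cis can lactolise while the aldol and oxa-Michael steps remain reversible; the lactol carbon forms as an anomer mixture and is oxidised in step 10. The step needs γ-deprotonation at the methyl group and not at the chain methylene, aldol before oxa-Michael, and addition of a hindered phenol to a fully substituted β-carbon; the accessible methyl protons, the low reactivity of the β,β-disubstituted iminium ion towards intermolecular attack, the intramolecular delivery of the phenol and the lactol trap should secure these.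

Step 10
Reactants: 16 bridged lactol
Product: 17 (2R,6R)-10-methyl-2-[(4R,8S)-4,8,12-trimethyltridec-11-en-1-yl]-8-(triisopropylsilyloxy)-2H,6H-2,6-methano-1,5-benzodioxocin-4(3H)-one (bridged lactone)
Conditions: nPr4N[RuO4] (5 mol%), N-methylmorpholine N-oxide, 4 Å MS, CH2Cl2, rt
Reagents that add atoms: none
Why: Ley–Griffith oxidation of a lactol to the δ-lactone, which removes the anomeric mixture and should leave the trisubstituted alkene, the aryl silyl ether and both bridgehead centres untouched.

Step 11
Reactants: 17 bridged lactone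
Product: 19 2-[(2R)-8-methyl-2-[(4R,8S)-4,8,12-trimethyltridec-11-en-1-yl]-6-(triisopropylsilyloxy)-3,4-dihydro-2H-chromen-2-yl]acetic acid, via triethylsilyl ester 18 (not isolated)
Conditions: Et3SiH, BF3·OEt2, CH2Cl2, −40 to 0 °C; aqueous work-up
Reagents that add atoms: none
Why: Ionic hydrogenation of a benzylic C–O bond: BF3 activates the lactone, C4–O ionises to a cation stabilised through the ring by O1, Et3SiH delivers hydride, and the carboxylate leaves as its silyl ester so that no strong Brønsted acid is free to protonate the chain alkene; C2 is not involved.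

Step 12
Reactants: 19 chroman-2-ylacetic acid
Product: 21 triisopropyl{[(2R)-2,8-dimethyl-2-[(4R,8S)-4,8,12-trimethyltridec-11-en-1-yl]-3,4-dihydro-2H-chromen-6-yl]oxy}silane, via Barton ester 20 (not isolated)
Conditions: N-hydroxypyridine-2-thione, DCC, DMAP (cat.), CH2Cl2, rt, dark; then t-BuSH, hν (tungsten lamp), rt
Reagents that add atoms: none
Why: Barton reductive decarboxylation: photolysis of the thiohydroxamate ester gives an acyloxy radical that loses CO2, and the primary radical on the C2 methylene takes hydrogen from the thiol faster than it can rearrange, leaving the C2 methyl group with C2 configuration unchanged because C2 is never a radical centre.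

Step 13
Reactants: 21 silyl ether of the target
Product: 22 (2R)-2,8-dimethyl-2-[(4R,8S)-4,8,12-trimethyltridec-11-en-1-yl]-3,4-dihydro-2H-chromen-6-ol (target, CNP0221369.1)
Conditions: Bu4NF, THF, 0 °C
Reagents that add atoms: none
Why: Fluoride-mediated cleavage of an aryl silyl ether, to which the chroman, the alkene and the three stereocentres are inert.

**Compound list**

1 | (S)-3-bromo-2-methylpropan-1-ol | BrC[C@@H](C)CO | starting material
2 | (S)-1-bromo-3-chloro-2-methylpropane | BrC[C@@H](C)CCl | intermediate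
3 | (R)-citronellyl bromide, (6R)-8-bromo-2,6-dimethyloct-2-ene | CC(C)=CCC[C@@H](C)CCBr | starting material
4 | [(3R)-3,7-dimethyloct-6-en-1-yl]magnesium bromide | CC(C)=CCC[C@@H](C)CC[Mg]Br | intermediate
5 | (6S,10R)-11-chloro-2,6,10-trimethylundec-2-ene | CC(C)=CCC[C@@H](C)CCC[C@@H](C)CCl | intermediate
6 | [(2R,6S)-2,6,10-trimethylundec-9-en-1-yl]magnesium chloride | CC(C)=CCC[C@@H](C)CCC[C@@H](C)C[Mg]Cl | intermediate
7 | trimethyl{[(6R,10S)-6,10,14-trimethylpentadeca-2,13-dien-2-yl]oxy}silane | CC(C)=CCC[C@@H](C)CCC[C@@H](C)CCC=C(C)O[Si](C)(C)C | intermediate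
8 | (6R,10S)-6,10,14-trimethylpentadec-13-en-2-one | CC(C)=CCC[C@@H](C)CCC[C@@H](C)CCCC(C)=O | intermediate
9 | ethyl (2E,7R,11S)-3,7,11,15-tetramethylhexadeca-2,14-dienoate | CC(C)=CCC[C@@H](C)CCC[C@@H](C)CCC/C(C)=C/C(=O)OCC | intermediate
10 | (2E,7R,11S)-3,7,11,15-tetramethylhexadeca-2,14-dien-1-ol | CC(C)=CCC[C@@H](C)CCC[C@@H](C)CCC/C(C)=C/CO | intermediate
11 | (2E,7R,11S)-3,7,11,15-tetramethylhexadeca-2,14-dienal | CC(C)=CCC[C@@H](C)CCC[C@@H](C)CCC/C(C)=C/C=O | intermediate
12 | methylhydroquinone (2-methylbenzene-1,4-diol) | Cc1cc(O)ccc1O | starting material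
13 | 2-methyl-4-(triisopropylsilyloxy)phenol | Cc1cc(O[Si](C(C)C)(C(C)C)C(C)C)ccc1O | intermediate
14 | 2-hydroxy-3-methyl-5-(triisopropylsilyloxy)benzaldehyde | Cc1cc(O[Si](C(C)C)(C(C)C)C(C)C)cc(C=O)c1O | intermediate
15 | 2-[(2R,4R)-4-hydroxy-8-methyl-2-[(4R,8S)-4,8,12-trimethyltridec-11-en-1-yl]-6-(triisopropylsilyloxy)-3,4-dihydro-2H-chromen-2-yl]acetaldehyde | CC(C)=CCC[C@@H](C)CCC[C@@H](C)CCC[C@]1(CC=O)C[C@@H](O)c2cc(O[Si](C(C)C)(C(C)C)C(C)C)cc(C)c2O1 | intermediate
16 | (2R,6R)-10-methyl-2-[(4R,8S)-4,8,12-trimethyltridec-11-en-1-yl]-8-(triisopropylsilyloxy)-3,4-dihydro-2H,6H-2,6-methano-1,5-benzodioxocin-4-ol (bridged lactol, anomer mixture) | CC(C)=CCC[C@@H](C)CCC[C@@H](C)CCC[C@]12CC(O)O[C@H](C1)c3cc(O[Si](C(C)C)(C(C)C)C(C)C)cc(C)c3O2 | intermediate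
17 | (2R,6R)-10-methyl-2-[(4R,8S)-4,8,12-trimethyltridec-11-en-1-yl]-8-(triisopropylsilyloxy)-2H,6H-2,6-methano-1,5-benzodioxocin-4(3H)-one (bridged lactone) | CC(C)=CCC[C@@H](C)CCC[C@@H](C)CCC[C@]12CC(=O)O[C@H](C1)c3cc(O[Si](C(C)C)(C(C)C)C(C)C)cc(C)c3O2 | intermediate
18 | triethylsilyl 2-[(2R)-8-methyl-2-[(4R,8S)-4,8,12-trimethyltridec-11-en-1-yl]-6-(triisopropylsilyloxy)-3,4-dihydro-2H-chromen-2-yl]acetate | CC(C)=CCC[C@@H](C)CCC[C@@H](C)CCC[C@]1(CC(=O)O[Si](CC)(CC)CC)CCc2cc(O[Si](C(C)C)(C(C)C)C(C)C)cc(C)c2O1 | intermediate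
19 | 2-[(2R)-8-methyl-2-[(4R,8S)-4,8,12-trimethyltridec-11-en-1-yl]-6-(triisopropylsilyloxy)-3,4-dihydro-2H-chromen-2-yl]acetic acid | CC(C)=CCC[C@@H](C)CCC[C@@H](C)CCC[C@]1(CC(=O)O)CCc2cc(O[Si](C(C)C)(C(C)C)C(C)C)cc(C)c2O1 | intermediate
20 | 2-thioxopyridin-1(2H)-yl 2-[(2R)-8-methyl-2-[(4R,8S)-4,8,12-trimethyltridec-11-en-1-yl]-6-(triisopropylsilyloxy)-3,4-dihydro-2H-chromen-2-yl]acetate (Barton ester) | CC(C)=CCC[C@@H](C)CCC[C@@H](C)CCC[C@]1(CC(=O)On3ccccc3=S)CCc2cc(O[Si](C(C)C)(C(C)C)C(C)C)cc(C)c2O1 | intermediate
21 | triisopropyl{[(2R)-2,8-dimethyl-2-[(4R,8S)-4,8,12-trimethyltridec-11-en-1-yl]-3,4-dihydro-2H-chromen-6-yl]oxy}silane | CC(C)=CCC[C@@H](C)CCC[C@@H](C)CCC[C@]1(C)CCc2cc(O[Si](C(C)C)(C(C)C)C(C)C)cc(C)c2O1 | intermediate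
22 | (2R)-2,8-dimethyl-2-[(4R,8S)-4,8,12-trimethyltridec-11-en-1-yl]-3,4-dihydro-2H-chromen-6-ol | CC(C)=CCC[C@@H](C)CCC[C@@H](C)CCC[C@]1(C)CCc2cc(O)cc(C)c2O1 | target

**Step count and risks**

Total step count: 13. Longest linear sequence: 11 steps (steps 1–6, then 9–13); steps 7 and 8 run in parallel.

Steps most likely to fail:

1. Step 9. The oxa-Michael closure may show poor or reversed facial selectivity at C2, the dienamine may form by deprotonation at the chain methylene instead of the methyl group, or turnover may stall because the phenol is flanked by a methyl group.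
 Fallback (sets out from 14, uses Grignard reagent 6 made from chloride 5, comes back at 21): C2 would be set by an enantioselective Wacker-type oxypalladation with carbonylative trapping, with the 2-methyl group present from the start and the acetate arm supplying C1' and C2'.
 - Wittig reaction of 14 with 1-(triphenylphosphoranylidene)propan-2-one (toluene, 80 °C) should give (E)-4-[2-hydroxy-3-methyl-5-(triisopropylsilyloxy)phenyl]but-3-en-2-one F1.
 - Hydrogenation (H2, Pd/C, EtOAc; no other alkene is present in this fragment) should give 4-[2-hydroxy-3-methyl-5-(triisopropylsilyloxy)phenyl]butan-2-one F2.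
 - Methylenation (Ph3P=CH2 in excess, THF) should give 2-methyl-6-(3-methylbut-3-en-1-yl)-4-(triisopropylsilyloxy)phenol F3.
 - Pd(OCOCF3)2 (cat.) with (S,S)-Bn-BOXAX, p-benzoquinone, CO (1 atm) and MeOH should close the dihydropyran ring by 6-exo oxypalladation and trap the alkylpalladium as methyl 2-[(2S)-2,8-dimethyl-6-(triisopropylsilyloxy)-3,4-dihydro-2H-chromen-2-yl]acetate F4; this ligand enantiomer is expected to give the 2S ester, which has the spatial arrangement of the target.
 - LiAlH4 (THF, 0 °C) should give 2-[(2S)-2,8-dimethyl-6-(triisopropylsilyloxy)-3,4-dihydro-2H-chromen-2-yl]ethan-1-ol F5, and TsCl/pyridine its tosylate 2-[(2S)-2,8-dimethyl-6-(triisopropylsilyloxy)-3,4-dihydro-2H-chromen-2-yl]ethyl 4-methylbenzenesulfonate F6.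
 - Li2CuCl4-catalysed coupling of F6 with Grignard reagent 6 (THF, −10 °C to rt) joins C2' to C3' and should give 21, which step 13 converts to 22. Steps 4–6 and 9–12 are then not needed.

2. Step 11. The Lewis acid may protonate or activate the C11'=C12' alkene, leading to reduction of the chain double bond or cation–olefin side reactions, or may cleave the aryl silyl ether before the benzylic C–O bond is reduced.
 Fallback (sets out from 16, comes back at 21): both the formyl carbon and the C4 oxygen would be removed without any cationic hydride transfer.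
 - Tsuji–Wilkinson decarbonylation of the open hydroxy aldehyde form of 16 (RhCl(PPh3)3, stoichiometric, toluene, reflux) should give (2R,4R)-2,8-dimethyl-2-[(4R,8S)-4,8,12-trimethyltridec-11-en-1-yl]-6-(triisopropylsilyloxy)-3,4-dihydro-2H-chromen-4-ol F7.
 - Dehydration of the benzylic alcohol with the Burgess reagent (benzene, 50 °C) should give triisopropyl{[(2R)-2,8-dimethyl-2-[(4R,8S)-4,8,12-trimethyltridec-11-en-1-yl]-2H-chromen-6-yl]oxy}silane F8.
 - Diimide (2-nitrobenzenesulfonohydrazide, Et3N, CH2Cl2, rt) should reduce the cis-disubstituted, styrene-type C3=C4 bond in preference to the trisubstituted chain alkene and give 21. Steps 10–12 are then not needed.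

3. Step 3. Methyl vinyl ketone may polymerise or undergo 1,2-addition, and Wurtz-type homocoupling may occur while the Grignard reagent forms from the β-branched chloride.
 Fallback (sets out from 5, comes back at 8): the three-carbon ketone unit would be introduced by cross-coupling with a masked ketone electrophile instead of conjugate addition.
 - Grignard reagent 6, made from 5 as in step 3, would be coupled with 2-(2-bromoethyl)-2-methyl-1,3-dioxolane (Li2CuCl4 cat., THF, 0 °C) to give 2-methyl-2-[(4R,8S)-4,8,12-trimethyltridec-11-en-1-yl]-1,3-dioxolane F9.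
 - Mild hydrolysis (pyridinium p-toluenesulfonate, acetone/H2O, 50 °C) should release 8 without touching the trisubstituted alkene.

**Further compounds**

F1 | step 9 | (E)-4-[2-hydroxy-3-methyl-5-(triisopropylsilyloxy)phenyl]but-3-en-2-one | CC(=O)/C=C/c1cc(O[Si](C(C)C)(C(C)C)C(C)C)cc(C)c1O
F2 | step 9 | 4-[2-hydroxy-3-methyl-5-(triisopropylsilyloxy)phenyl]butan-2-one | CC(=O)CCc1cc(O[Si](C(C)C)(C(C)C)C(C)C)cc(C)c1O
F3 | step 9 | 2-methyl-6-(3-methylbut-3-en-1-yl)-4-(triisopropylsilyloxy)phenol | CC(=C)CCc1cc(O[Si](C(C)C)(C(C)C)C(C)C)cc(C)c1O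
F4 | step 9 | methyl 2-[(2S)-2,8-dimethyl-6-(triisopropylsilyloxy)-3,4-dihydro-2H-chromen-2-yl]acetate | COC(=O)C[C@]1(C)CCc2cc(O[Si](C(C)C)(C(C)C)C(C)C)cc(C)c2O1
F5 | step 9 | 2-[(2S)-2,8-dimethyl-6-(triisopropylsilyloxy)-3,4-dihydro-2H-chromen-2-yl]ethan-1-ol | OCC[C@]1(C)CCc2cc(O[Si](C(C)C)(C(C)C)C(C)C)cc(C)c2O1
F6 | step 9 | 2-[(2S)-2,8-dimethyl-6-(triisopropylsilyloxy)-3,4-dihydro-2H-chromen-2-yl]ethyl 4-methylbenzenesulfonate | Cc1ccc(cc1)S(=O)(=O)OCC[C@]1(C)CCc2cc(O[Si](C(C)C)(C(C)C)C(C)C)cc(C)c2O1
F7 | step 11 | (2R,4R)-2,8-dimethyl-2-[(4R,8S)-4,8,12-trimethyltridec-11-en-1-yl]-6-(triisopropylsilyloxy)-3,4-dihydro-2H-chromen-4-ol | CC(C)=CCC[C@@H](C)CCC[C@@H](C)CCC[C@]1(C)C[C@@H](O)c2cc(O[Si](C(C)C)(C(C)C)C(C)C)cc(C)c2O1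
F8 | step 11 | triisopropyl{[(2R)-2,8-dimethyl-2-[(4R,8S)-4,8,12-trimethyltridec-11-en-1-yl]-2H-chromen-6-yl]oxy}silane | CC(C)=CCC[C@@H](C)CCC[C@@H](C)CCC[C@]1(C)C=Cc2cc(O[Si](C(C)C)(C(C)C)C(C)C)cc(C)c2O1
F9 | step 3 | 2-methyl-2-[(4R,8S)-4,8,12-trimethyltridec-11-en-1-yl]-1,3-dioxolane | CC(C)=CCC[C@@H](C)CCC[C@@H](C)CCCC1(C)OCCO1
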